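## Retrosynthetic overview

1. Feature (flavanone numbering, primes for ring B): in ring C, O1 bridges the benzylic stereocentre C2 and the ring-A fusion carbon C8a. C8a is ortho to C4a, which carries the C4 ketone. The C8a–O1 bond can therefore be made by SNAr on a C8a–F bond while C2–O, C2–C3 and C2–C1' stay untouched.
2. 20 ⇒ 19 (loss of two MOM groups) ⇒ 16 (Claisen–Cope relay O5 → C6 → C8). The 5-O-prenyl ether protects O5 through the key step and later supplies the C8 prenyl group.
3. 16 ⇒ (S)-β-hydroxy ketone 13 (C8a–O1, retentive SNAr) ⇒ 2'-fluorochalcone 11. The C2–O bond comes from Cu-catalysed enantioselective β-borylation and retentive oxidation, because methyl-ketone aldols to electron-rich benzaldehydes are reversible and poorly face-selective.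
4. 11 ⇒ acetophenone 5 (from 5-fluororesorcinol 1: C-acetylation, 4-O-MOM, 6-O-prenyl) + aldehyde 10 (from 4-hydroxy-2-methoxybenzaldehyde 6: O-prenylation, aromatic Claisen to the 1,1-dimethylallyl group, MOM).
5. Ring order: rings A and B are bought; ring C is the only ring made, in step 9.

Key step: step 9

Assumption: the sense of induction of the copper–Josiphos boryl transfer in step 8 is taken from simple β-aryl enones; both ligand antipodes are sold, so the antipode is used, with nothing else changed, should a first run give the (R)-carbinol.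

## Route

Step 1
Reactants: 1 5-fluororesorcinol
Product: 2 1-(2-fluoro-4,6-dihydroxyphenyl)ethanone
Conditions: AcOH, ZnCl2, 140 °C
Reagents that add atoms: acetic acid, CC(=O)O
Why: Nencki reaction (Friedel–Crafts C-acylation of a resorcinol): C4 of 1 is para to one hydroxyl and ortho to the other while C2 is crowded by both, so the acetyl group should enter next to fluorine as it does next to methyl in orcinol, and the hydrogen-bonded, deactivated ketone should not acylate twice.

Step 2
Reactants: 2 1-(2-fluoro-4,6-dihydroxyphenyl)ethanone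
Product: 3 1-[2-fluoro-6-hydroxy-4-(methoxymethoxy)phenyl]ethanone
Conditions: MOMCl (1.05 equiv), K2CO3, acetone, 0 °C → rt
Reagents that add atoms: chloromethyl methyl ether, COCCl
Why: Williamson-type O-alkylation that should pick the 4-OH, which is para to the ketone, more acidic and free, over the 6-OH, which is locked in a hydrogen bond to the carbonyl oxygen.

Step 3
Reactants: 3 1-[2-fluoro-6-hydroxy-4-(methoxymethoxy)phenyl]ethanone; 4 prenyl bromide
Product: 5 1-[2-fluoro-4-(methoxymethoxy)-6-(3-methylbut-2-enyloxy)phenyl]ethanone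
Conditions: K2CO3, DMF, 50 °C
Reagents that add atoms: none
Why: Williamson ether synthesis on the only phenol left, where the polar solvent and gentle warming break the chelate, carbonate in DMF favours O- over C-alkylation, and the weakly nucleophilic phenoxide should leave the aryl fluoride alone.

Step 4
Reactants: 6 4-hydroxy-2-methoxybenzaldehyde; 4 prenyl bromide
Product: 7 2-methoxy-4-(3-methylbut-2-enyloxy)benzaldehyde
Conditions: K2CO3, DMF, rt
Reagents that add atoms: none
Why: Williamson ether synthesis on an acidic para-formyl phenol with a primary allylic bromide, which should alkylate at oxygen by SN2 without allylic transposition.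

Step 5
Reactants: 7 2-methoxy-4-(3-methylbut-2-enyloxy)benzaldehyde
Product: 9 4-hydroxy-2-methoxy-5-(2-methylbut-3-en-2-yl)benzaldehyde, via ortho-dienone 8 (not isolated)
Conditions: EtOH–H2O (4:1), 130 °C, sealed tube
Reagents that add atoms: none
Why: Aromatic Claisen rearrangement: the [3,3] shift inverts the prenyl unit and delivers it as the 1,1-dimethylallyl group to C5 and not to C3, which is hemmed in by the methoxy group, while the protic medium speeds both the shift and the enolisation of 8, so that a further Cope shift to the formyl-bearing para carbon should stay minor.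

Step 6
Reactants: 9 4-hydroxy-2-methoxy-5-(2-methylbut-3-en-2-yl)benzaldehyde
Product: 10 2-methoxy-4-(methoxymethoxy)-5-(2-methylbut-3-en-2-yl)benzaldehyde
Conditions: MOMCl, K2CO3, acetone, rt
Reagents that add atoms: chloromethyl methyl ether, COCCl
Why: Williamson-type O-alkylation with the small, reactive MOMCl, which should still reach the phenoxide beside the tertiary alkyl group and which masks the phenol against the bases of steps 7 to 9.

Step 7
Reactants: 5 1-[2-fluoro-4-(methoxymethoxy)-6-(3-methylbut-2-enyloxy)phenyl]ethanone; 10 2-methoxy-4-(methoxymethoxy)-5-(2-methylbut-3-en-2-yl)benzaldehyde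
Product: 11 (2E)-1-[2-fluoro-4-(methoxymethoxy)-6-(3-methylbut-2-enyloxy)phenyl]-3-[2-methoxy-4-(methoxymethoxy)-5-(2-methylbut-3-en-2-yl)phenyl]prop-2-en-1-one
Conditions: KOH, EtOH–THF, 0 °C → rt
Reagents that add atoms: none
Why: Claisen–Schmidt condensation (aldol addition, then E1cB loss of water) gives the conjugated (E)-enone under thermodynamic control, all ethers and acetals are base-stable, and hydroxide or ethoxide solvated by ethanol should be too poor an SNAr nucleophile at room temperature to attack the C–F bond.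

Step 8
Reactants: 11 the (E)-2'-fluorochalcone
Product: 13 (3S)-1-[2-fluoro-4-(methoxymethoxy)-6-(3-methylbut-2-enyloxy)phenyl]-3-hydroxy-3-[2-methoxy-4-(methoxymethoxy)-5-(2-methylbut-3-en-2-yl)phenyl]propan-1-one, via benzylic boronate 12 (not isolated)
Conditions: CuCl (3 mol %), NaOt-Bu (5 mol %), (R,Sp)-Josiphos SL-J001 (3.5 mol %), B2pin2 (1.1 equiv), MeOH (2 equiv), THF, rt; then NaBO3·4H2O, THF–H2O, rt
Reagents that add atoms: bis(pinacolato)diboron, CC1(C)OB(OC1(C)C)B1OC(C)(C)C(C)(C)O1 (Bpin of 12); sodium perborate, [Na+].[Na+].O[B-]1(O)OO[B-](O)(O)OO1 (hydroxyl oxygen of 13)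
Why: Copper(I)-catalysed enantioselective conjugate borylation followed by perborate oxidation: the ligated Cu–Bpin species adds across the enone and the chiral diphosphine directs boron to the Si face of C-β to set (S)-12, methanol protonates the enolate, the C–B to C–O 1,2-shift runs with retention to give (S)-13, and the unactivated prenyl and hindered vinyl groups should not compete with the enone for 1.1 equivalents of diboron.

Step 9
Reactants: 13 the (3S)-β-hydroxy ketone
Product: 16 (2S)-2-[2-methoxy-4-(methoxymethoxy)-5-(2-methylbut-3-en-2-yl)phenyl]-7-(methoxymethoxy)-5-(3-methylbut-2-enyloxy)chroman-4-one, via potassium alkoxide 14 (not isolated), via Meisenheimer adduct 15 (not isolated)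
Conditions: KHMDS (1.0 equiv), THF–DMPU (9:1), 0.01 M, −78 → −20 °C; pH 7 buffer at −20 °C
Reagents that add atoms: none
Why: KHMDS removes the carbinol proton of 13 (O–H far faster than C3–H at −78 °C) and, on warming, alkoxide 14 adds to the fluorine-bearing carbon C8a to give σ-adduct 15, whose charge is spread over C4a, C6 and C8 and out to the C4 carbonyl oxygen, before fluoride leaves as insoluble KF and ring A rearomatises. The closest known reaction type is the intramolecular SNAr etherification of alkoxides onto o-fluoroaryl ketones that gives chroman-4-ones and, from 1,3-diketone enolates, chromones. Ring C closes as a six-membered ring, exo with respect to the C–F bond that breaks and endo-trig with respect to the C8a=C4a π bond that relays the charge to the ketone, and the three-atom tether lets oxygen reach C8a perpendicular to the arene plane. No stereocentre is created, and C2 keeps its (S) configuration because only the O–H bond is broken and never C2–O, C2–C3 or C2–C1', so the strongly donor-substituted benzylic position gets no chance to ionise. The step needs attack at C8a to beat retro-aldol cleavage, E1cB dehydration and later enolisation of 16, and this is secured by the single leaving group, by both ring-A alkoxy groups being meta to C8a on carbons that carry no charge in 15, by the weakly coordinating potassium ion in THF–DMPU that avoids an alkoxide–carbonyl chelate holding oxygen away from C8a, by high dilution that slows every bimolecular proton transfer and any aldol recombination but not the cyclisation, and by one equivalent of base that leaves no soluble base once 14 is spent. Whatever dehydrates ends as fluorochalcone 11, which has no ortho oxygen and cannot close, so side reactions should cost recyclable material (11, 5, 10) rather than enantiopurity.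

Step 10
Reactants: 16 the (2S)-5-O-prenyl flavanone
Product: 19 (2S)-5-hydroxy-2-[2-methoxy-4-(methoxymethoxy)-5-(2-methylbut-3-en-2-yl)phenyl]-7-(methoxymethoxy)-8-(3-methylbut-2-enyl)chroman-4-one, via ortho-dienone 17 (not isolated), via para-dienone 18 (not isolated)
Conditions: Eu(fod)3 (10 mol %), NaHCO3, PhCl, 85 °C
Reagents that add atoms: none
Why: Europium(III)-catalysed tandem aromatic Claisen–Cope (para-Claisen) rearrangement: Eu(fod)3 bound between the C4 carbonyl and O5 triggers the [3,3] shift to C6, the only free ortho carbon, the crowded ortho-dienone 17 passes the allyl unit on to C8 by a Cope shift that restores the linear prenyl group, para-dienone 18 enolises to the chelated 5-phenol, and no bond at C2 takes part.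

Step 11
Reactants: 19 the (2S)-8-prenyl-7,4'-di-O-MOM flavanone
Product: 20 (2S)-5,7-dihydroxy-2-[4-hydroxy-2-methoxy-5-(2-methylbut-3-en-2-yl)phenyl]-8-(3-methylbut-2-enyl)chroman-4-one
Conditions: HCl (1 M in MeOH), rt
Reagents that add atoms: none
Why: Acid-catalysed transacetalisation of the two aryl MOM ethers to dimethoxymethane, which runs through an oxocarbenium ion at room temperature, whereas protonation of the olefins (chroman or dihydrobenzofuran formation) and ionisation of the C2–O1 bond need stronger acid or heat, and no base ever meets the free 4'-phenol, whose phenoxide could open ring C through a quinone methide.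

## Compound list

1 | 5-fluororesorcinol | Oc1cc(O)cc(F)c1 | starting material
2 | 1-(2-fluoro-4,6-dihydroxyphenyl)ethanone | CC(=O)c1c(F)cc(O)cc1O | intermediate
3 | 1-[2-fluoro-6-hydroxy-4-(methoxymethoxy)phenyl]ethanone | CC(=O)c1c(F)cc(OCOC)cc1O | intermediate
4 | prenyl bromide (1-bromo-3-methylbut-2-ene) | CC(C)=CCBr | starting material
5 | 1-[2-fluoro-4-(methoxymethoxy)-6-(3-methylbut-2-enyloxy)phenyl]ethanone | CC(=O)c1c(F)cc(OCOC)cc1OCC=C(C)C | intermediate
6 | 4-hydroxy-2-methoxybenzaldehyde | COc1cc(O)ccc1C=O | starting material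
7 | 2-methoxy-4-(3-methylbut-2-enyloxy)benzaldehyde | COc1cc(OCC=C(C)C)ccc1C=O | intermediate
8 | ortho-dienone, racemic 6-methoxy-3-(2-methylbut-3-en-2-yl)-4-oxocyclohexa-1,5-diene-1-carbaldehyde | O=C1C=C(OC)C(C=O)=CC1C(C)(C)C=C | intermediate
9 | 4-hydroxy-2-methoxy-5-(2-methylbut-3-en-2-yl)benzaldehyde | C=CC(C)(C)c1cc(C=O)c(OC)cc1O | intermediate
10 | 2-methoxy-4-(methoxymethoxy)-5-(2-methylbut-3-en-2-yl)benzaldehyde | C=CC(C)(C)c1cc(C=O)c(OC)cc1OCOC | intermediate
11 | (2E)-1-[2-fluoro-4-(methoxymethoxy)-6-(3-methylbut-2-enyloxy)phenyl]-3-[2-methoxy-4-(methoxymethoxy)-5-(2-methylbut-3-en-2-yl)phenyl]prop-2-en-1-one | C=CC(C)(C)c1cc(/C=C/C(=O)c2c(F)cc(OCOC)cc2OCC=C(C)C)c(OC)cc1OCOC | intermediate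
12 | (3S)-1-[2-fluoro-4-(methoxymethoxy)-6-(3-methylbut-2-enyloxy)phenyl]-3-[2-methoxy-4-(methoxymethoxy)-5-(2-methylbut-3-en-2-yl)phenyl]-3-(4,4,5,5-tetramethyl-1,3,2-dioxaborolan-2-yl)propan-1-one | C=CC(C)(C)c1cc([C@@H](B2OC(C)(C)C(C)(C)O2)CC(=O)c2c(F)cc(OCOC)cc2OCC=C(C)C)c(OC)cc1OCOC | intermediate
13 | (3S)-1-[2-fluoro-4-(methoxymethoxy)-6-(3-methylbut-2-enyloxy)phenyl]-3-hydroxy-3-[2-methoxy-4-(methoxymethoxy)-5-(2-methylbut-3-en-2-yl)phenyl]propan-1-one | C=CC(C)(C)c1cc([C@@H](O)CC(=O)c2c(F)cc(OCOC)cc2OCC=C(C)C)c(OC)cc1OCOC | intermediate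
14 | potassium (S)-alkoxide of 13 | C=CC(C)(C)c1cc([C@@H]([O-])CC(=O)c2c(F)cc(OCOC)cc2OCC=C(C)C)c(OC)cc1OCOC.[K+] | intermediate
15 | Meisenheimer adduct, potassium (2S)-8a-fluoro-2-aryl-7-(methoxymethoxy)-5-(3-methylbut-2-enyloxy)-2,3-dihydro-8aH-chromen-4-olate (aryl as in 13; C8a unassigned) | C=CC(C)(C)c1cc([C@@H]2CC([O-])=C3C(OCC=C(C)C)=CC(OCOC)=CC3(F)O2)c(OC)cc1OCOC.[K+] | intermediate
16 | (2S)-2-[2-methoxy-4-(methoxymethoxy)-5-(2-methylbut-3-en-2-yl)phenyl]-7-(methoxymethoxy)-5-(3-methylbut-2-enyloxy)chroman-4-one | C=CC(C)(C)c1cc([C@@H]2CC(=O)c3c(OCC=C(C)C)cc(OCOC)cc3O2)c(OC)cc1OCOC | intermediate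
17 | ortho-dienone, (2S)-2-aryl-7-(methoxymethoxy)-6-(2-methylbut-3-en-2-yl)-2,3-dihydrochromene-4,5(6H)-dione (C6 unassigned) | C=CC(C)(C)c1cc([C@@H]2CC(=O)C3=C(O2)C=C(OCOC)C(C(C)(C)C=C)C3=O)c(OC)cc1OCOC | intermediate
18 | para-dienone, (2S)-2-aryl-7-(methoxymethoxy)-8-(3-methylbut-2-enyl)-2,3-dihydrochromene-4,5(8H)-dione (C8 unassigned) | C=CC(C)(C)c1cc([C@@H]2CC(=O)C3=C(O2)C(CC=C(C)C)C(OCOC)=CC3=O)c(OC)cc1OCOC | intermediate
19 | (2S)-5-hydroxy-2-[2-methoxy-4-(methoxymethoxy)-5-(2-methylbut-3-en-2-yl)phenyl]-7-(methoxymethoxy)-8-(3-methylbut-2-enyl)chroman-4-one | C=CC(C)(C)c1cc([C@@H]2CC(=O)c3c(O)cc(OCOC)c(CC=C(C)C)c3O2)c(OC)cc1OCOC | intermediate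
20 | (2S)-5,7-dihydroxy-2-[4-hydroxy-2-methoxy-5-(2-methylbut-3-en-2-yl)phenyl]-8-(3-methylbut-2-enyl)chroman-4-one | C=CC(C)(C)c1cc([C@@H]2CC(=O)c3c(O)cc(O)c(CC=C(C)C)c3O2)c(OC)cc1O | target

## Step count and risks

Total step count: 11.

Longest linear sequence: 8 steps. This is steps 1, 2, 3, 7, 8, 9, 10, 11 from 1, and the branch from 6 through steps 4, 5, 6 is equally long.

**Step 9 (key step).**
- What may go wrong: alkoxide 14 may fragment by retro-aldol cleavage. It may also be drained by proton transfer and E1cB loss of hydroxide faster than it attacks C8a. Recombination of the fragments, or enolisation and ring opening of 16 by unspent alkoxide, would erode the enantiomeric purity.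
- Fallback, from 11 back to 16: fluorine is exchanged for oxygen before any stereocentre exists, and the configuration is secured afterwards by resolution. Chalcone 11 is treated with 2-(methylsulfonyl)ethanol and NaH in DMF. This intermolecular SNAr gives the 2-(methylsulfonyl)ethyl aryl ether F1, which loses methyl vinyl sulfone in the same flask and leaves the 2'-hydroxychalcone F2. NaOAc in refluxing EtOH closes ring C by oxa-Michael addition to the racemic flavanone F3. A kinetic resolution by asymmetric transfer hydrogenation (Ru or Rh (R,R)-TsDPEN catalyst, HCO2H–Et3N, EtOAc) should reduce the (2R)-enantiomer to the cis-(2R,4R)-flavan-4-ol F4. It should leave the (2S)-flavanone 16, which is separated by chromatography.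

**Step 10.**
- What may go wrong: the sigmatropic relay may stall after the first shift through early enolisation of the ortho-dienone. The ether may simply lose its prenyl group. Lewis acid and heat may also open ring C reversibly at the donor-substituted benzylic carbon and lower the enantiomeric purity.
- Fallback, from 5 back to 20: the relay is moved to the achiral acetophenone, where heat cannot harm a stereocentre. Ketone 5 is heated in N,N-diethylaniline at 200 °C. The thermal Claisen–Cope sequence gives the 3-prenyl-6-hydroxyacetophenone F5, and MOMCl with NaH in DMF gives the bis-MOM ketone F6. Condensation with 10 as in step 7 gives the 3'-prenyl fluorochalcone F7. Borylation as in step 8 gives the boronate F8, which is oxidised in the same flask to the (S)-β-hydroxy ketone F9. Closure as in step 9 gives the (2S)-5,7,4'-tri-O-MOM-8-prenylflavanone F10, and the conditions of step 11 remove all three MOM groups to give 20.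

**Step 8.**
- What may go wrong: facial selectivity may be poor or boryl-cupration slow, because the β-aryl group is ortho-substituted and strongly donating.
- Fallback, from 5 and 10 back to 13: the stereocentre is set in a C–C bond-forming step instead. Ketone 5 is converted with LDA and then TMSCl (THF, −78 °C) into the trimethylsilyl enol ether F11. F11 is added to aldehyde 10 in a Lewis-base-catalysed Mukaiyama aldol reaction: SiCl4, chiral binaphthyldiamine-derived bisphosphoramide (5 mol %, antipode chosen for Si-face attack on the aldehyde), i-Pr2NEt, CH2Cl2, −78 °C. Aqueous KF–NaHCO3 work-up releases 13.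

## Further compounds

F1 | step 9 | (2E)-1-[4-(methoxymethoxy)-2-(3-methylbut-2-enyloxy)-6-(2-methylsulfonylethoxy)phenyl]-3-[2-methoxy-4-(methoxymethoxy)-5-(2-methylbut-3-en-2-yl)phenyl]prop-2-en-1-one | C=CC(C)(C)c1cc(/C=C/C(=O)c2c(OCCS(C)(=O)=O)cc(OCOC)cc2OCC=C(C)C)c(OC)cc1OCOC
F2 | step 9 | (2E)-1-[2-hydroxy-4-(methoxymethoxy)-6-(3-methylbut-2-enyloxy)phenyl]-3-[2-methoxy-4-(methoxymethoxy)-5-(2-methylbut-3-en-2-yl)phenyl]prop-2-en-1-one | C=CC(C)(C)c1cc(/C=C/C(=O)c2c(O)cc(OCOC)cc2OCC=C(C)C)c(OC)cc1OCOC
F3 | step 9 | racemic 2-[2-methoxy-4-(methoxymethoxy)-5-(2-methylbut-3-en-2-yl)phenyl]-7-(methoxymethoxy)-5-(3-methylbut-2-enyloxy)chroman-4-one | C=CC(C)(C)c1cc(C2CC(=O)c3c(OCC=C(C)C)cc(OCOC)cc3O2)c(OC)cc1OCOC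
F4 | step 9 | (2R,4R)-2-[2-methoxy-4-(methoxymethoxy)-5-(2-methylbut-3-en-2-yl)phenyl]-7-(methoxymethoxy)-5-(3-methylbut-2-enyloxy)chroman-4-ol | C=CC(C)(C)c1cc([C@H]2C[C@@H](O)c3c(OCC=C(C)C)cc(OCOC)cc3O2)c(OC)cc1OCOC
F5 | step 10 | 1-[2-fluoro-6-hydroxy-4-(methoxymethoxy)-3-(3-methylbut-2-enyl)phenyl]ethanone | CC(=O)c1c(F)c(CC=C(C)C)c(OCOC)cc1O
F6 | step 10 | 1-[2-fluoro-4,6-bis(methoxymethoxy)-3-(3-methylbut-2-enyl)phenyl]ethanone | CC(=O)c1c(F)c(CC=C(C)C)c(OCOC)cc1OCOC
F7 | step 10 | (2E)-1-[2-fluoro-4,6-bis(methoxymethoxy)-3-(3-methylbut-2-enyl)phenyl]-3-[2-methoxy-4-(methoxymethoxy)-5-(2-methylbut-3-en-2-yl)phenyl]prop-2-en-1-one | C=CC(C)(C)c1cc(/C=C/C(=O)c2c(F)c(CC=C(C)C)c(OCOC)cc2OCOC)c(OC)cc1OCOC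
F8 | step 10 | (3S)-1-[2-fluoro-4,6-bis(methoxymethoxy)-3-(3-methylbut-2-enyl)phenyl]-3-[2-methoxy-4-(methoxymethoxy)-5-(2-methylbut-3-en-2-yl)phenyl]-3-(4,4,5,5-tetramethyl-1,3,2-dioxaborolan-2-yl)propan-1-one | C=CC(C)(C)c1cc([C@@H](B2OC(C)(C)C(C)(C)O2)CC(=O)c2c(F)c(CC=C(C)C)c(OCOC)cc2OCOC)c(OC)cc1OCOC
F9 | step 10 | (3S)-1-[2-fluoro-4,6-bis(methoxymethoxy)-3-(3-methylbut-2-enyl)phenyl]-3-hydroxy-3-[2-methoxy-4-(methoxymethoxy)-5-(2-methylbut-3-en-2-yl)phenyl]propan-1-one | C=CC(C)(C)c1cc([C@@H](O)CC(=O)c2c(F)c(CC=C(C)C)c(OCOC)cc2OCOC)c(OC)cc1OCOC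
F10 | step 10 | (2S)-2-[2-methoxy-4-(methoxymethoxy)-5-(2-methylbut-3-en-2-yl)phenyl]-5,7-bis(methoxymethoxy)-8-(3-methylbut-2-enyl)chroman-4-one | C=CC(C)(C)c1cc([C@@H]2CC(=O)c3c(OCOC)cc(OCOC)c(CC=C(C)C)c3O2)c(OC)cc1OCOC
F11 | step 8 | {1-[2-fluoro-4-(methoxymethoxy)-6-(3-methylbut-2-enyloxy)phenyl]ethenyloxy}trimethylsilane | C=C(O[Si](C)(C)C)c1c(F)cc(OCOC)cc1OCC=C(C)C
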